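## Structural features

The target (C20H24O7) is a furanoheliangolide: a ten-membered carbocycle C1–C10 in which C3 and C10 are joined by an oxygen atom, so that O, C3, C2, C1 and C10 form a furan-3(2H)-one (ring A; C1 ketone, C2=C3 enol ether), and which is fused along C6–C7 to a trans α-methylene-γ-butyrolactone (ring C; O6–C12, C11=C13). C4=C5 is a Z trisubstituted alkene carrying the hydroxymethyl carbon C15 on C4; C8 carries the 3-methylbutanoate and C10 is quaternary (C14 methyl, ether oxygen). C6 (R), C7 (R) and C8 (R) are contiguous: H6 is β, H7 is α, and the C8 oxygen is β and cis to C11. C10 (S) is separated from this triad by the C9 methylene and holds its oxygen bridge on the β face. Fragile groups are the α-methylene lactone (conjugate addition, hydride and enolate chemistry), the two acyloxy groups flanking C7 (lactone migration from O6 to O8, β-elimination once C8 is a ketone), the vinylogous ester and the allylic C6–O and C15–O bonds. The real difficulty is the strained, bridged ten-membered ring together with the remote link between C10 and the C6–C8 triad. The key step exploits the fact that C3 and C10 with their bridging oxygen are the 2- and 5-positions of a furan whose 3- and 4-positions are C2 and C1: a Diels–Alder reaction of this furan with a C8=C9 alkene creates quaternary C10 (bond C9–C10) and a temporary C3–C8 bond that closes a six-membered ring B (C3–C4=C5–C6–C7–C8), which a later fragmentation opens into the macrocycle. One stereochemical point decides the design of the cycloaddition substrate: in the exo adduct of 10S configuration, O6 and C11 are trans-diaxial on ring B, which a closed trans-lactone cannot span, so O6 is held on the C8 boron during the cycloaddition and the lactone is closed only after the fragmentation.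

## Logic of the disconnections

29 from 28. Cut: the O15–Si bond and the two C1–OMe bonds; no skeletal bond. Both masks are acid-labile and fall together, so the last step needs only dilute aqueous acid and no base or nucleophile near the methylene lactone. Demand: the allylic ketal and the silyl ether must hydrolyse faster than the two esters.

28 from 27. Cut: the C8 O–acyl bond. The ester is put on after the methylenation so that no second enolisable ester is present during enolate chemistry. Demand: acylation of a hindered secondary alcohol without addition to C13.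

27 from 24. Cut: C11=C13. The methylene group must be absent during the cycloaddition (it would be a competing dienophile) and during the hydride reduction (conjugate reduction). Demand: a lactone enolate formed next to a free C8 alkoxide, with the ketal still masking C1.

24 from 23. Cut: C8–H. The C8 carbonyl is what the fragmentation delivers. Demand: hydride on the α face of C8.

23 from 20. In this direction C3–C8 is re-formed (C2=C3 and C8=O become C2–Br and C8–OH) and the lactone bond O6–C12 is opened to an ethyl ester. The gain is the replacement of a strained bridged ten-membered ring by a rigid polycycle in which all stereochemistry is readable. Demands: C2–Br antiperiplanar to C3–C8, and a C6 alkoxide that lactonises faster than it triggers retro-aldol cleavage.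

20 from 18 through 19. Cut: C8–O back to C8–B (also O6–H back to O6–B), then C2–Br and one C1–OMe back to the C1=C2 enol ether. Boron stores the C8 oxygen with retention; bromine must enter exo, anti to the bond that is to break.

18 from 17. Cut: C9–C10 and C3–C8 (retro-[4+2]). Two rings, two skeletal bonds and three stereocentres are removed at once, leaving a 2,3,5-trisubstituted furan and a 1,1-disubstituted alkenylboron. If O6 were acylated by C12 at this stage, the trans-lactone would fix the C5–C6–C7–C8 torsion with the sign opposite to that of the exo ring fusion needed for 10S; ring B of the required adduct would be a boat and the 10-epimer would be favoured. O6 is therefore bonded to boron, which makes the required face the only one the alkene can offer. Demands: exo closure and survival of the B–O6 bond on heating.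

17 from 10 and 14. Cut: C6–C7 and the O6–B bond. One allylboration joins the two halves, creates C6 and C7 and leaves the alkenylboron on C8. Demands: syn relative configuration (from the Z allylboronate) and absolute control by a chiral acid.

14 from 13, and 13 from 11 and 12. Cut: the C8–B and C9–B bonds, then C7–C11 by a [3,3] shift. The whole C7–C12 unit with both boron atoms comes from two commodity chemicals. Demand: diboration of the terminal allene double bond only, with Z geometry.

10 from 9, and 9 from 4 and 6. Cut: the C3–C4 bond between furan and alkene (the aldehyde is an oxidation-level adjustment). The trisubstituted Z alkene comes with fixed geometry from a vinyl iodide. Demand: coupling with retention, in the presence of a free hydroxyl.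

6 from 5. Cut: C4–I and C5–H. A hydroxyl-directed trans-hydroalumination of a symmetric butynediol derivative sets regio- and stereochemistry.

4 from 3, and 3 from 1. Cut: C1–OMe and C10–C14. Both substituents are introduced on commercial 3-bromofuran; the C2 proton is removed selectively next to bromine.

## Other disconnections considered

Alternative 1: The cut runs through the furanone itself (O–C3 and C10–C14, the methyl arriving on C10 by migration) and leaves C6–C7 open for a later ring closure. In the forward step AuCl3 (trivalent gold) activates the C2≡C3 triple bond, the carbonyl oxygen on C10 closes onto C3 and the methyl group shifts from C1 to C10, giving the furanone A1. In its favour: the furanone and quaternary C10 appear early under mild, nearly neutral conditions, the C8 ester, the C11–C13 acrylate unit and C15 are already at the right oxidation level, and no late enolate chemistry is needed. Against it here: the configuration of C10 would have to be relayed from a carbinol centre set under weak 1,3-control from C8, and the ten-membered ring with C6 and C7 would still have to come from a macrocyclisation that fights the full ring strain and creates two stereocentres. Compared with the chosen plan: on structure A1 is the better intermediate in functional-group economy (all carbons and the ester in place, where 18 lacks C13 and the ester); on mechanism a cationic cyclisation with 1,2-shift replaces a pericyclic step, but the strain problem is only postponed, whereas the chosen plan stores it in a polycycle and releases it by fragmentation; on step economy the two are about equal up to the ring closure, after which the alternative carries the larger risk.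

Alternative 2: The cut is at C7–C8 and C11–C13 on the lactone. In the forward step a sulfur-stabilised C8 acyl-anion equivalent adds 1,4 to C7 of a chiral-pool butenolide, and the lactone enolate is intercepted at C11 by an iminium electrophile in the same flask, giving A2. In its favour: C6 comes from the chiral pool, C7 and C11 follow by reliable anti addition and anti trapping, C13 is carried from the start as an aminomethyl group that unmasks by quaternisation and elimination, and C10 is pre-set in the nucleophile. Against it here: the furanone, the C4=C5 alkene and above all the ten-membered ring remain to be built after A2; a basic amine and a dithiane must be carried and removed in a sensitive setting. Compared with the chosen plan: on structure the alternative is the better one in stereochemical certainty at C6, C7 and C10 (each from a defined source) and in the early placement of C13; on mechanism an ionic three-component coupling solves the lactone but not the macrocycle; on step economy it needs more steps after its key step than the chosen plan needs after 18.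

Alternative 3: The cut forms C1–C10 and cleaves C3–C8 in one [3,3] shift. In the forward step KH with 18-crown-6 generates the C8 alkoxide of the 1,5-diene C1=C2–C3–C8–C9=C10, and the anionic oxy-Cope rearrangement gives the oxygen-bridged cyclodecadienone A3 with the C8 ketone. In its favour: it uses the same logic as the chosen plan (a temporary C3–C8 bond and ring expansion) in a single concerted, stereospecific and strongly accelerated step from a chiral-pool cyclohexane; on this point it is the equal or the better of the two-stage cycloaddition and fragmentation. Against it here: A3 is far from the target in oxidation state. C1 is an ether that must become a ketone with C2=C3 in conjugation, C15 is a methyl group, and C11–C13 is an isopropenyl group without the C12 carboxyl. Several late allylic oxidations would have to be told apart, and the configuration at C10 depends on a chair or boat transition state. Compared with the chosen plan: on structure the chosen route brings O1, O15 and C12 at the right level through the key step; on mechanism both break C3–C8, once pericyclically and once by fragmentation; on step economy the alternative is shorter to the ring and longer afterwards.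

Key step: step 9

Remark: atom numbers C1–C15 are those of the target skeleton (C1 ketone carbon, C3–O–C10 bridge, O6 lactone oxygen, C8 ester carbon, C13 methylene, C14 methyl on C10, C15 hydroxymethyl on C4) and are used for all intermediates and their stereodescriptors.

Remark: in steps 8–11 O6 is bonded to boron and C12 is an ethyl ester; no carbon–carbon bond of the cycloaddition precursor or of the cycloadduct is affected, and the lactone bond O6–C12 is closed in step 12.

Remark: (S)-TRIP is (S)-3,3'-bis(2,4,6-triisopropylphenyl)-1,1'-binaphthyl-2,2'-diyl hydrogen phosphate; the S acid is chosen by analogy with the usual sense of induction for aryl and alkenyl aldehydes and its sense should be confirmed on a model aldehyde.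

## Steps

Step 1
Reactants: 1 3-bromofuran
Product: 3 3-bromo-2-methylfuran, via 3-bromo-2-furyllithium 2 (not isolated)
Conditions: LiN(iPr)2, THF, -78 °C; MeI, -78 °C to rt
Reagents that add atoms: iodomethane, CI
Why: The amide base removes H2, the most acidic proton (between the ring oxygen and bromine), without halogen–metal exchange; the heteroaryllithium is methylated (directed lithiation and alkylation). This methyl group becomes C14.

Step 2
Reactants: 3 3-bromo-2-methylfuran
Product: 4 3-methoxy-2-methylfuran
Conditions: NaOMe, CuBr (10 mol %), MeOH/DMF, 100 °C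
Reagents that add atoms: sodium methoxide, C[O-].[Na+]
Why: Copper-catalysed Ullmann-type methoxylation of a heteroaryl bromide; the product is a volatile, acid-sensitive enol-ether-like furan and is distilled and stored over base.

Step 3
Reactants: 5 4-[(tert-butyldimethylsilyl)oxy]but-2-yn-1-ol
Product: 6 (2Z)-4-[(tert-butyldimethylsilyl)oxy]-3-iodobut-2-en-1-ol
Conditions: NaAlH2(OCH2CH2OMe)2, THF, 0 °C; I2, -78 to 0 °C
Reagents that add atoms: iodine, II
Why: Hydroxyl-directed trans-hydroalumination places hydride on C5 and aluminium on C4 in a five-membered alkoxyaluminate; iodinolysis with retention gives the Z vinyl iodide with iodine cis to the CH2OH carbon (C6).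

Step 4
Reactants: 4 3-methoxy-2-methylfuran; 6 (2Z)-4-[(tert-butyldimethylsilyl)oxy]-3-iodobut-2-en-1-ol
Product: 9 (2Z)-4-[(tert-butyldimethylsilyl)oxy]-3-(4-methoxy-5-methylfuran-2-yl)but-2-en-1-ol, via (4-methoxy-5-methylfuran-2-yl)lithium 7 (not isolated), via chloro(4-methoxy-5-methylfuran-2-yl)zinc 8 (not isolated)
Conditions: 4 (2.2 equiv), n-BuLi, THF, -78 to 0 °C; ZnCl2; then 6, Pd(PPh3)4 (5 mol %), 45 °C
Reagents that add atoms: none
Why: Lithiation occurs at the only free α-position of the furan; after transmetalation to zinc a Negishi coupling joins C3 to C4 with retention of alkene geometry, so C6 ends cis to the furan; the excess zinc reagent tolerates the free hydroxyl.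

Step 5
Reactants: 9 (2Z)-4-[(tert-butyldimethylsilyl)oxy]-3-(4-methoxy-5-methylfuran-2-yl)but-2-en-1-ol
Product: 10 (2Z)-4-[(tert-butyldimethylsilyl)oxy]-3-(4-methoxy-5-methylfuran-2-yl)but-2-enal
Conditions: MnO2, CH2Cl2, rt, dark
Reagents that add atoms: none
Why: Neutral allylic oxidation with MnO2 leaves the acid-sensitive furan and the Z geometry untouched; the enal is used without storage.

Step 6
Reactants: 11 prop-2-yn-1-ol; 12 triethyl orthoacetate
Product: 13 ethyl penta-3,4-dienoate
Conditions: EtCO2H (cat.), 140 °C, distil off EtOH
Reagents that add atoms: none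
Why: Johnson–Claisen rearrangement of the propargyl ketene acetal forms C7–C11 and the terminal allene in one operation.

Step 7
Reactants: 13 ethyl penta-3,4-dienoate
Product: 14 ethyl (3Z)-4,5-bis(4,4,5,5-tetramethyl-1,3,2-dioxaborolan-2-yl)pent-3-enoate
Conditions: B2pin2, Pt(dba)2 (3 mol %), PCy3 (6 mol %), toluene, 50 °C
Reagents that add atoms: bis(pinacolato)diboron, CC1(C)OB(OC1(C)C)B1OC(C)(C)C(C)(C)O1
Why: Zerovalent-platinum-catalysed syn diboration of a monosubstituted allene goes to the terminal double bond with the bulky phosphine and from the face remote from the substituent, which gives the Z allylboronate with the vinyl boron on C8.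

Step 8
Reactants: 10 (2Z)-4-[(tert-butyldimethylsilyl)oxy]-3-(4-methoxy-5-methylfuran-2-yl)but-2-enal; 14 ethyl (3Z)-4,5-bis(4,4,5,5-tetramethyl-1,3,2-dioxaborolan-2-yl)pent-3-enoate
Product: 17 ethyl 2-[(4R,5S)-5-{(1Z)-3-[(tert-butyldimethylsilyl)oxy]-2-(4-methoxy-5-methylfuran-2-yl)prop-1-en-1-yl}-2-hydroxy-3-methylidene-1,2-oxaborolan-4-yl]acetate (6S,7R in skeleton numbering), via O6-pinacolboryl ether 15 (not isolated), via (6S,7R)-hydroxy ester pinacol alkenylboronate 16 (not isolated)
Conditions: (S)-TRIP (5 mol %), 4 Å MS, toluene, -30 °C to rt; then NaIO4, NH4OAc, acetone/H2O, rt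
Reagents that add atoms: water, O
Why: Allylboration through a closed chair transition state with the Z γ-substituent axial forms C6–C7 with syn O6/C11 (the later trans-lactone relationship), and the chiral phosphoric acid selects the aldehyde face for 6S,7R. Periodate then cleaves the pinacol esters and the freed alkenylboronic acid closes onto the C6 hydroxyl as a five-membered hemiboronate, which also keeps O6 from lactonising.

Step 9
Reactants: 17 ethyl 2-[(4R,5S)-5-{(1Z)-3-[(tert-butyldimethylsilyl)oxy]-2-(4-methoxy-5-methylfuran-2-yl)prop-1-en-1-yl}-2-hydroxy-3-methylidene-1,2-oxaborolan-4-yl]acetate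
Product: 18 tether-exo cycloadduct (3S,6S,7R,8S,10S): C3–O–C10 oxygen bridge; C1(OMe)=C2 enol ether; ring B C3–C4=C5–C6–C7–C8; endo boron on C8 as B(OH) bonded to O6; CH2CO2Et on C7; CH2OTBS on C4; CH3 on C10
Conditions: toluene (0.005 M), 2,6-di-tert-butyl-4-methylphenol (cat.), base-washed sealed vessel, 100 °C; cooled and used at once
Reagents that add atoms: none
Why: Thermal, concerted but asynchronous [4+2] cycloaddition of normal electron demand between the electron-rich 3-methoxyfuran (C3=C2–C1=C10) and the alkenylboron C8=C9, whose vacant boron orbital lowers the LUMO; the closest known reaction type is the intramolecular Diels–Alder reaction of furans, here with an alkenylboronate dienophile that is held in addition by a boron–oxygen tether. Ring B (C3–C4=C5–C6–C7–C8) closes through the four-atom tether in the exo mode, the only one a tether this short allows, so that C7 lies syn to the oxygen bridge and boron is endo; the oxanorbornene (O, C3, C2, C1, C10, C9, C8) is the cycloaddition ring itself. C3, C8 and C10 are created together and are fixed by one element, the 1,2-oxaborolane: C3 can reach C8 only on the face of the exocyclic alkene that is cis to C5 on C6, which in the exo mode gives 3S,8S,10S from 6S,7R. In 18 ring B is a half-chair with O6 and boron 1,3-diaxial (bridged) and C11 axial; with O6 acylated by C12 instead, the trans-lactone would force the opposite sign of the C5–C6–C7–C8 torsion, ring B of the 10S adduct would have to be a boat and the equilibrium would favour the 10-epimer. The step therefore needs face selectivity (C10) and exo selectivity; the first is secured covalently by the O6–B ring, the second by the tether length. The cycloaddition is reversible, so 18 is carried directly into step 10, which removes the C1=C2 double bond.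

Step 10
Reactants: 18 tether-exo cycloadduct (3S,6S,7R,8S,10S)
Product: 19 exo-2-bromo-1,1-dimethoxy derivative of 18 (2R,3S,6S,7R,8S,10S), isolated as the hemiboronate after aqueous work-up
Conditions: N-bromosuccinimide, 2,6-lutidine, MeOH/CH2Cl2, -78 to -40 °C
Reagents that add atoms: N-bromosuccinimide, O=C1CCC(=O)N1Br; methanol, CO
Why: Bromoketalisation of the enol ether, by far the most electron-rich alkene present: bromine enters C2 from the exo face (syn to the oxygen bridge) and methanol captures the C1 oxocarbenium ion. The exo C2–Br bond is antiperiplanar to C3–C8 and the adduct can no longer revert.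

Step 11
Reactants: 19 exo-2-bromo-1,1-dimethoxy derivative of 18
Product: 20 diol (2R,3R,6R,7S,8R,10S): endo C8–OH and C6–OH; CH2CO2Et on C7; exo C2–Br; C1(OMe)2
Conditions: NaBO3·4H2O, THF/H2O, 0 °C to rt
Reagents that add atoms: sodium perborate, [Na+].[O-]OB=O
Why: Oxidation of the tertiary C8–B bond by 1,2-migration from boron to oxygen with retention, and hydrolysis of the O6–B bond; the mild perborate leaves the bromide, the ketal and the ester alone. O6 and C11 remain trans-diaxial on ring B, so the hydroxy ester does not lactonise.

Step 12
Reactants: 20 diol (2R,3R,6R,7S,8R,10S)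
Product: 23 (6R,7S,10S)-15-[(tert-butyldimethylsilyl)oxy]-1,1-dimethoxy-8-oxo-3,10-epoxygermacra-2,4Z-dien-12,6-olide, via dipotassium 6,8-dialkoxide 21 (not isolated), via ring-opened 8-oxo ester C6 potassium alkoxide 22 (not isolated)
Conditions: KN(SiMe3)2 (2.2 equiv), THF, -78 to -20 °C; AcOH, -78 °C; NaHCO3 work-up, Et3N-deactivated silica
Reagents that add atoms: none
Why: Grob fragmentation: the C8 alkoxide pushes out the antiperiplanar exo bromide across C3–C8, giving the C8 ketone, the C2=C3 enol ether and the ten-membered ring. In the now flexible macrocycle the C6 alkoxide closes onto the ethyl ester (5-exo-trig) to the trans-lactone. C6, C7 and C10 are untouched.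

Step 13
Reactants: 23 (6R,7S,10S)-15-[(tert-butyldimethylsilyl)oxy]-1,1-dimethoxy-8-oxo-3,10-epoxygermacra-2,4Z-dien-12,6-olide
Product: 24 (6R,7R,8R,10S)-15-[(tert-butyldimethylsilyl)oxy]-8-hydroxy-1,1-dimethoxy-3,10-epoxygermacra-2,4Z-dien-12,6-olide
Conditions: NaBH4, MeOH/CH2Cl2, -78 to -40 °C
Reagents that add atoms: none
Why: Chemoselective ketone reduction (lactone, ketal and enol ether are inert at this temperature). Hydride should add from the α face, that of H7, anti to the lactone carbon C11 on the neighbouring centre and away from the β oxygen bridge, which places the hydroxyl β and cis to C11 as in the target; the sense is not secured and is covered at the end.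

Step 14
Reactants: 24 (6R,7R,8R,10S)-15-[(tert-butyldimethylsilyl)oxy]-8-hydroxy-1,1-dimethoxy-3,10-epoxygermacra-2,4Z-dien-12,6-olide
Product: 27 (6R,7R,8R,10S)-15-[(tert-butyldimethylsilyl)oxy]-8-hydroxy-1,1-dimethoxy-3,10-epoxygermacra-2,4Z,11(13)-trien-12,6-olide, via 11-(dimethylaminomethyl) lactone 25 (not isolated), via trimethylammonium iodide 26 (not isolated)
Conditions: LiN(iPr)2 (2.3 equiv), THF, -78 °C; CH2=NMe2+ I-, -78 to -20 °C; then MeI, MeOH, rt; then NaHCO3 (aq), CH2Cl2
Reagents that add atoms: N,N-dimethylmethyleneiminium iodide, C=[N+](C)C.[I-]
Why: The alkoxide/lactone-enolate dianion is aminomethylated at C11 anti to C8 (Mannich reaction); quaternisation and mild base elimination then give the exocyclic methylene. While it is an enolate the lactone cannot migrate to O8, and the ketal keeps C1 unreactive.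

Step 15
Reactants: 27 (6R,7R,8R,10S)-15-[(tert-butyldimethylsilyl)oxy]-8-hydroxy-1,1-dimethoxy-3,10-epoxygermacra-2,4Z,11(13)-trien-12,6-olide
Product: 28 8-O-(3-methylbutanoyl) derivative of 27 (6R,7R,8R,10S)
Conditions: (Me2CHCH2CO)2O, DMAP (cat.), Et3N, CH2Cl2, 0 °C to rt
Reagents that add atoms: 3-methylbutanoic anhydride, CC(C)CC(=O)OC(=O)CC(C)C
Why: Nucleophile-catalysed acylation of the only free hydroxyl with retention at C8; the conditions are non-acidic (ketal) and only weakly nucleophilic (methylene lactone).

Step 16
Reactants: 28 8-O-(3-methylbutanoyl) derivative of 27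
Product: 29 (6R,7R,8R,10S)-15-hydroxy-8-(3-methylbutanoyloxy)-1-oxo-3,10-epoxygermacra-2,4Z,11(13)-trien-12,6-olide (CNP0171896.1)
Conditions: HF (48 % aq)/MeCN 1:19, 0 °C to rt
Reagents that add atoms: water, O
Why: One mild acid treatment hydrolyses the allylic dimethyl ketal to the furanone carbonyl (through a doubly oxygen-stabilised cation) and cleaves the primary allylic silyl ether; esters, lactone and the methylene group are stable to these conditions and no stereocentre is touched.

## Compound list

1 | 3-bromofuran | Brc1ccoc1 | starting material
2 | 3-bromo-2-furyllithium | [Li]c1occc1Br | intermediate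
3 | 3-bromo-2-methylfuran | Cc1occc1Br | intermediate
4 | 3-methoxy-2-methylfuran | COc1ccoc1C | intermediate
5 | 4-[(tert-butyldimethylsilyl)oxy]but-2-yn-1-ol | OCC#CCO[Si](C)(C)C(C)(C)C | starting material
6 | (2Z)-4-[(tert-butyldimethylsilyl)oxy]-3-iodobut-2-en-1-ol | OC/C=C(\I)CO[Si](C)(C)C(C)(C)C | intermediate
7 | (4-methoxy-5-methylfuran-2-yl)lithium | [Li]c1cc(OC)c(C)o1 | intermediate
8 | chloro(4-methoxy-5-methylfuran-2-yl)zinc | Cl[Zn]c1cc(OC)c(C)o1 | intermediate
9 | (2Z)-4-[(tert-butyldimethylsilyl)oxy]-3-(4-methoxy-5-methylfuran-2-yl)but-2-en-1-ol | Cc1oc(cc1OC)/C(CO[Si](C)(C)C(C)(C)C)=C\CO | intermediate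
10 | (2Z)-4-[(tert-butyldimethylsilyl)oxy]-3-(4-methoxy-5-methylfuran-2-yl)but-2-enal | Cc1oc(cc1OC)/C(CO[Si](C)(C)C(C)(C)C)=C\C=O | intermediate
11 | prop-2-yn-1-ol | C#CCO | starting material
12 | triethyl orthoacetate | CCOC(C)(OCC)OCC | starting material
13 | ethyl penta-3,4-dienoate | C=C=CCC(=O)OCC | intermediate
14 | ethyl (3Z)-4,5-bis(4,4,5,5-tetramethyl-1,3,2-dioxaborolan-2-yl)pent-3-enoate | CCOC(=O)C/C=C(\CB1OC(C)(C)C(C)(C)O1)B1OC(C)(C)C(C)(C)O1 | intermediate
15 | ethyl (3R,4S,5Z)-7-[(tert-butyldimethylsilyl)oxy]-6-(4-methoxy-5-methylfuran-2-yl)-4-[(pinacolatoboryl)oxy]-3-[1-(pinacolatoboryl)ethenyl]hept-5-enoate | Cc1oc(cc1OC)/C(CO[Si](C)(C)C(C)(C)C)=C\[C@@H](OB2OC(C)(C)C(C)(C)O2)[C@H](CC(=O)OCC)C(=C)B3OC(C)(C)C(C)(C)O3 | intermediate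
16 | ethyl (3R,4S,5Z)-7-[(tert-butyldimethylsilyl)oxy]-4-hydroxy-6-(4-methoxy-5-methylfuran-2-yl)-3-[1-(pinacolatoboryl)ethenyl]hept-5-enoate | Cc1oc(cc1OC)/C(CO[Si](C)(C)C(C)(C)C)=C\[C@@H](O)[C@H](CC(=O)OCC)C(=C)B2OC(C)(C)C(C)(C)O2 | intermediate
17 | ethyl 2-[(4R,5S)-5-{(1Z)-3-[(tert-butyldimethylsilyl)oxy]-2-(4-methoxy-5-methylfuran-2-yl)prop-1-en-1-yl}-2-hydroxy-3-methylidene-1,2-oxaborolan-4-yl]acetate | Cc1oc(cc1OC)/C(CO[Si](C)(C)C(C)(C)C)=C\[C@H]2OB(O)C(=C)[C@H]2CC(=O)OCC | intermediate
18 | tether-exo cycloadduct (3S,6S,7R,8S,10S); C1(OMe)=C2 enol ether; endo C8 boron bonded to O6 | C[C@@]12C[C@@]3(B4O)[C@@H](CC(=O)OCC)[C@H](O4)C=C(CO[Si](C)(C)C(C)(C)C)[C@]3(O1)C=C2OC | intermediate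
19 | exo-2-bromo-1,1-dimethoxy derivative of 18 (2R,3S,6S,7R,8S,10S) | C[C@@]12C[C@@]3(B4O)[C@@H](CC(=O)OCC)[C@H](O4)C=C(CO[Si](C)(C)C(C)(C)C)[C@]3(O1)[C@@H](Br)C2(OC)OC | intermediate
20 | 6,8-diol (2R,3R,6R,7S,8R,10S) with C7 CH2CO2Et; exo C2–Br; C1(OMe)2 | C[C@@]12C[C@@]3(O)[C@@H](CC(=O)OCC)[C@H](O)C=C(CO[Si](C)(C)C(C)(C)C)[C@]3(O1)[C@@H](Br)C2(OC)OC | intermediate
21 | dipotassium 6,8-dialkoxide of 20 | C[C@@]12C[C@@]3([O-])[C@@H](CC(=O)OCC)[C@H]([O-])C=C(CO[Si](C)(C)C(C)(C)C)[C@]3(O1)[C@@H](Br)C2(OC)OC.[K+].[K+] | intermediate
22 | potassium C6 alkoxide of the ring-opened 8-oxo ethyl ester (6R,7S,10S) | [O-][C@@H]1/C=C(/CO[Si](C)(C)C(C)(C)C)C2=CC(OC)(OC)[C@](C)(CC(=O)[C@H]1CC(=O)OCC)O2.[K+] | intermediate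
23 | (6R,7S,10S)-15-[(tert-butyldimethylsilyl)oxy]-1,1-dimethoxy-8-oxo-3,10-epoxygermacra-2,4Z-dien-12,6-olide | C1C(=O)O[C@@H]2/C=C(/CO[Si](C)(C)C(C)(C)C)C3=CC(OC)(OC)[C@](C)(CC(=O)[C@@H]12)O3 | intermediate
24 | (6R,7R,8R,10S)-15-[(tert-butyldimethylsilyl)oxy]-8-hydroxy-1,1-dimethoxy-3,10-epoxygermacra-2,4Z-dien-12,6-olide | C1C(=O)O[C@@H]2/C=C(/CO[Si](C)(C)C(C)(C)C)C3=CC(OC)(OC)[C@](C)(C[C@@H](O)[C@@H]12)O3 | intermediate
25 | (11R)-11-(dimethylaminomethyl) derivative of 24; aminomethyl group anti to C8 | CN(C)C[C@@H]1C(=O)O[C@@H]2/C=C(/CO[Si](C)(C)C(C)(C)C)C3=CC(OC)(OC)[C@](C)(C[C@@H](O)[C@@H]12)O3 | intermediate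
26 | trimethylammonium iodide of 25 | C[N+](C)(C)C[C@@H]1C(=O)O[C@@H]2/C=C(/CO[Si](C)(C)C(C)(C)C)C3=CC(OC)(OC)[C@](C)(C[C@@H](O)[C@@H]12)O3.[I-] | intermediate
27 | (6R,7R,8R,10S)-15-[(tert-butyldimethylsilyl)oxy]-8-hydroxy-1,1-dimethoxy-3,10-epoxygermacra-2,4Z,11(13)-trien-12,6-olide | C=C1C(=O)O[C@@H]2/C=C(/CO[Si](C)(C)C(C)(C)C)C3=CC(OC)(OC)[C@](C)(C[C@@H](O)[C@@H]12)O3 | intermediate
28 | 8-O-(3-methylbutanoyl) derivative of 27 (6R,7R,8R,10S) | C=C1C(=O)O[C@@H]2/C=C(/CO[Si](C)(C)C(C)(C)C)C3=CC(OC)(OC)[C@](C)(C[C@@H](OC(=O)CC(C)C)[C@@H]12)O3 | intermediate
29 | (6R,7R,8R,10S)-15-hydroxy-8-(3-methylbutanoyloxy)-1-oxo-3,10-epoxygermacra-2,4Z,11(13)-trien-12,6-olide (CNP0171896.1) | C=C1C(=O)O[C@@H]2/C=C(/CO)C3=CC(=O)[C@](C)(C[C@@H](OC(=O)CC(C)C)[C@@H]12)O3 | target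

## Step count and least certain steps

Total: 16 steps. Longest linear sequence: 13 steps from 1 (steps 1, 2, 4, 5, 8–16).

Step 9 (key step). Most likely to go wrong: incomplete conversion and reversion of the enol-ether adduct during concentration or chromatography, because furan cycloadditions are equilibria and the aromatic diene is easily regenerated. The fallback sets out from 17 and comes back at 19. The cycloaddition is run in wet toluene with pyridinium p-toluenesulfonate, so that the enol ether of 18 is hydrolysed as it forms (a non-aromatic enol ether is protonated far more readily than the furan of 17); the resulting bridged C1 ketone F1 cannot revert. Pyrrolidone hydrotribromide in THF then brominates C2 from the exo face to the exo-2-bromo C1 ketone F2, and MeOSiMe3 with catalytic Me3SiOTf at -78 °C converts the ketone into the dimethyl ketal 19.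

Step 8. Most likely to go wrong: insufficient enantio- or diastereoselectivity in the acid-catalysed allylboration of an electron-rich β,β-disubstituted enal with a hindered 2-boryl allylboronate, or acid-induced isomerisation of the Z enal. The fallback sets out from 10 and 13 and comes back at 16, which is then isolated and converted into 17 by the periodate treatment of step 8. It is a copper-catalysed three-component coupling: CuCl/NaOt-Bu with a chiral bisphosphine and B2pin2 in THF adds Cu–B across the terminal double bond of 13, and the 2-boryl allylcopper adds to 10 through a closed six-membered transition state under base-only conditions; the alkoxide is turned over as 15, which gives 16 on aqueous work-up. No compound outside the list is made.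

Step 12. Most likely to go wrong: after the fragmentation the C6 alkoxide sits β to the new C8 ketone, so retro-aldol cleavage of C6–C7, or β-elimination of the C6 carboxylate once the lactone has formed, can compete with clean lactonisation. The fallback sets out from 20 and comes back at 23. The ester is saponified (LiOH, THF/H2O, 0 °C, buffered work-up) to the hydroxy acid F3. The lactone is then closed before the fragmentation with a carbodiimide and DMAP to the tricyclic bromo ketal lactone F4; activation makes this closure irreversible although ring B must adopt a boat, and only the secondary C6 hydroxyl can reach the acid. One equivalent of KN(SiMe3)2 then triggers the fragmentation of F4 to 23 with no alkoxide left in the flask.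

Step 13. Most likely to go wrong: hydride delivery to the β face of C8, because facial preference on a bridged ten-membered ring cannot be predicted safely; this would give the 8-epimer. The fallback sets out from 23 and comes back at 24. The reduction product, the 8-epimeric alcohol F5, is inverted by a Mitsunobu reaction with chloroacetic acid (PPh3, diisopropyl azodicarboxylate) to the 8R chloroacetate F6, which is cleaved within minutes by K2CO3 in MeOH at 0 °C to give 24.

## Further compounds

F1 | step 9 | C1 ketone of the cycloadduct (3S,6S,7R,8S,10S); boron on C8 bonded to O6 | C[C@@]12C[C@@]3(B4O)[C@@H](CC(=O)OCC)[C@H](O4)C=C(CO[Si](C)(C)C(C)(C)C)[C@]3(O1)CC2=O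
F2 | step 9 | exo-2-bromo C1 ketone (2R,3S,6S,7R,8S,10S) | C[C@@]12C[C@@]3(B4O)[C@@H](CC(=O)OCC)[C@H](O4)C=C(CO[Si](C)(C)C(C)(C)C)[C@]3(O1)[C@@H](Br)C2=O
F0 | step 8 | none | none
F3 | step 12 | hydroxy acid from 20 (2R,3R,6R,7S,8R,10S) | C[C@@]12C[C@@]3(O)[C@@H](CC(=O)O)[C@H](O)C=C(CO[Si](C)(C)C(C)(C)C)[C@]3(O1)[C@@H](Br)C2(OC)OC
F4 | step 12 | tricyclic bromo ketal with closed trans-lactone and free C8 hydroxyl (2R,3R,6R,7S,8R,10S) | C[C@@]12C[C@@]3(O)[C@H]4CC(=O)O[C@@H]4C=C(CO[Si](C)(C)C(C)(C)C)[C@]3(O1)[C@@H](Br)C2(OC)OC
F5 | step 13 | 8-epimer of 24 (6R,7R,8S,10S) | C1C(=O)O[C@@H]2/C=C(/CO[Si](C)(C)C(C)(C)C)C3=CC(OC)(OC)[C@](C)(C[C@H](O)[C@@H]12)O3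
F6 | step 13 | 8-O-chloroacetate of 24 (6R,7R,8R,10S) | C1C(=O)O[C@@H]2/C=C(/CO[Si](C)(C)C(C)(C)C)C3=CC(OC)(OC)[C@](C)(C[C@@H](OC(=O)CCl)[C@@H]12)O3
A1 | alternative 1 | furan-3(2H)-one, open between C6 and C7, with C8 ester and C11–C13 acrylate | C[C@@]1(C[C@@H](OC(=O)CC(C)C)/C=C(\CO[Si](CC)(CC)CC)C(=O)OC)OC(=CC1=O)/C(CO[Si](C)(C)C(C)(C)C)=C\COCc2ccc(OC)cc2
A2 | alternative 2 | trans,trans-trisubstituted lactone with C11 dimethylaminomethyl group and C8 dithiane | CN(C)C[C@@H]1C(=O)O[C@H](CO[Si](c2ccccc2)(c3ccccc3)C(C)(C)C)[C@H]1C4(C[C@@]5(C)COC(C)(C)O5)SCCCS4
A3 | alternative 3 | oxygen-bridged cyclodecadienone with C8 ketone and C1 ethyl ether | C[C@@]12CC(=O)[C@@H](C(C)=C)[C@H](O[Si](C)(C)C(C)(C)C)/C=C(/C)C(O1)=C[C@H]2OCC
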